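**Assumption:** the SMILES descriptor corresponds to the (S)-configured acetoxy carbon; ω-pentadecalactone, ethyl (S)-lactate and methyl pyruvate are taken as cheap commercial materials.

## Retrosynthetic overview

1. Target 21 ⇐ acetylation of hydroxy anhydride 20 ⇐ saponification of the (Z)-maleate diester 17; the cis-diacid closes spontaneously to the anhydride (the only ring, formed in step 11).
2. Maleate C=C ⇐ dehydration of the β-hydroxy diester 14.
3. Key C–C bond (the future ring C3–C4) ⇐ intermolecular aldol of the lithium enolate of methyl (S)-17-silyloxyoctadecanoate 10 with methyl pyruvate 11.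
4. 10 ⇐ Wittig olefination and hydrogenation of the C15 phosphonium salt 4 (from ω-pentadecalactone 1) with (S)-2-silyloxypropanal 7 (from ethyl (S)-lactate 5, the source of the stereocentre).

## Route

Step 1
Reactants: 1 ω-pentadecalactone
Product: 2 methyl 15-hydroxypentadecanoate
Conditions: MeOH, H2SO4 (cat.), reflux
Reagents that add atoms: methanol, CO
Why: Acid-catalysed transesterification (methanolysis) in a large excess of methanol opens the macrolactone to the acyclic hydroxy ester.

Step 2
Reactants: 2 methyl 15-hydroxypentadecanoate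
Product: 3 methyl 15-bromopentadecanoate
Conditions: CBr4, PPh3, CH2Cl2, 0 °C → rt
Reagents that add atoms: carbon tetrabromide, BrC(Br)(Br)Br
Why: Appel bromination converts the primary alcohol to the bromide under neutral conditions that leave the methyl ester untouched.

Step 3
Reactants: 3 methyl 15-bromopentadecanoate
Product: 4 (15-methoxy-15-oxopentadecyl)triphenylphosphonium bromide
Conditions: PPh3, MeCN, reflux, 48 h
Reagents that add atoms: triphenylphosphine, c1ccc(cc1)P(c1ccccc1)c1ccccc1
Why: SN2 quaternisation of triphenylphosphine by the unhindered primary bromide gives the Wittig salt.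

Step 4
Reactants: 5 ethyl (S)-lactate
Product: 6 ethyl (2S)-2-[(tert-butyldimethylsilyl)oxy]propanoate
Conditions: TBSCl, imidazole, DMF, 0 °C → rt
Reagents that add atoms: tert-butyldimethylsilyl chloride, CC(C)(C)[Si](C)(C)Cl
Why: Imidazole-promoted O-silylation protects the alcohol without touching the chiral-pool stereocentre, which becomes the (S)-carbinol carbon of the target.

Step 5
Reactants: 6 ethyl (2S)-2-[(tert-butyldimethylsilyl)oxy]propanoate
Product: 7 (2S)-2-[(tert-butyldimethylsilyl)oxy]propanal
Conditions: DIBAL-H (1.05 equiv), CH2Cl2, −78 °C; MeOH, then aq. Rochelle salt; used crude at once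
Reagents that add atoms: none
Why: DIBAL-H half-reduction at −78 °C stops at the aluminium hemiacetal, which releases the aldehyde only on work-up, so there is no over-reduction and the α-stereocentre is not epimerised.

Step 6
Reactants: 4 (15-methoxy-15-oxopentadecyl)triphenylphosphonium bromide; 7 (2S)-2-[(tert-butyldimethylsilyl)oxy]propanal
Product: 9 methyl (15Z,17S)-17-[(tert-butyldimethylsilyl)oxy]octadec-15-enoate, via phosphonium ylide 8 (not isolated)
Conditions: 4, NaHMDS, THF, −78 → 0 °C; then 7, −78 °C → rt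
Reagents that add atoms: none
Why: Salt-free Wittig olefination of a non-stabilised ylide is fast and cis-selective at low temperature; the phosphonium α-CH2 is deprotonated in preference to the remote ester, and the aldehyde stereocentre is kept.

Step 7
Reactants: 9 methyl (15Z,17S)-17-[(tert-butyldimethylsilyl)oxy]octadec-15-enoate
Product: 10 methyl (17S)-17-[(tert-butyldimethylsilyl)oxy]octadecanoate
Conditions: H2 (1 atm), PtO2 (cat.), EtOAc, rt
Reagents that add atoms: none
Why: Catalytic hydrogenation over platinum saturates the alkene with far less double-bond migration or allylic C–O hydrogenolysis than palladium, so the adjacent stereocentre stays (S).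

Step 8
Reactants: 10 methyl (17S)-17-[(tert-butyldimethylsilyl)oxy]octadecanoate; 11 methyl pyruvate
Product: 14 dimethyl 2-[(15S)-15-[(tert-butyldimethylsilyl)oxy]hexadecyl]-3-hydroxy-3-methylbutanedioate (mixture of C2/C3 diastereomers), via lithium enolate 12 (not isolated), via lithium aldolate 13 (not isolated)
Conditions: LDA (commercial solution, 1.1 equiv), THF, −78 °C; then 11 (1.5 equiv), −78 °C; AcOH quench at −78 °C
Reagents that add atoms: none
Why: Intermolecular aldol addition: the kinetic lithium ester enolate adds to the very electrophilic ketone carbonyl of methyl pyruvate faster than it enolises it at −78 °C; the two new stereocentres form without control and both are removed in step 9.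

Step 9
Reactants: 14 dimethyl 2-[(15S)-15-[(tert-butyldimethylsilyl)oxy]hexadecyl]-3-hydroxy-3-methylbutanedioate
Product: 16 dimethyl (2Z)-2-[(15S)-15-[(tert-butyldimethylsilyl)oxy]hexadecyl]-3-methylbut-2-enedioate, via tertiary tosylate 15 (not isolated)
Conditions: Ts2O, 2,6-di-tert-butyl-4-methylpyridine, pyridine, CH2Cl2, rt → 40 °C; then DBU, PhMe, 80 °C; chromatography
Reagents that add atoms: none
Why: Sulfonylation of the tertiary alcohol followed by DBU-induced β-elimination (E1cB/E2 at the acidic ester α-H) gives the conjugated tetrasubstituted diester with the maleate (Z) isomer expected to predominate; minor E or exo-methylene isomers are removed by chromatography.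

Step 10
Reactants: 16 dimethyl (2Z)-2-[(15S)-15-[(tert-butyldimethylsilyl)oxy]hexadecyl]-3-methylbut-2-enedioate
Product: 17 dimethyl (2Z)-2-[(15S)-15-hydroxyhexadecyl]-3-methylbut-2-enedioate
Conditions: 48% aq. HF, MeCN, 0 °C → rt
Reagents that add atoms: none
Why: Fluoride-driven desilylation under mildly acidic conditions cleaves the secondary TBS ether without affecting the methyl esters, the alkene geometry or the carbinol stereocentre.

Step 11
Reactants: 17 dimethyl (2Z)-2-[(15S)-15-hydroxyhexadecyl]-3-methylbut-2-enedioate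
Product: 20 3-[(15S)-15-hydroxyhexadecyl]-4-methylfuran-2,5-dione, via disodium salt 18 (not isolated), via free diacid 19 (not isolated)
Conditions: NaOH, THF/MeOH/H2O, 65 °C; then aq. HCl to pH 1, rt
Reagents that add atoms: sodium hydroxide, [Na+].[OH-]
Why: Saponification followed by acidification; the cis-dialkylmaleic acid cyclodehydrates spontaneously to the five-membered anhydride, whereas any residual E-diacid cannot close and is separated.

Step 12
Reactants: 20 3-[(15S)-15-hydroxyhexadecyl]-4-methylfuran-2,5-dione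
Product: 21 (2S)-16-(4-methyl-2,5-dioxo-2,5-dihydrofuran-3-yl)hexadecan-2-yl acetate
Conditions: Ac2O, pyridine, DMAP (cat.), CH2Cl2, 0 °C → rt
Reagents that add atoms: acetic anhydride, CC(=O)OC(C)=O
Why: DMAP-catalysed acetylation esterifies the secondary alcohol with retention (the C–O bond is not broken), and the dialkylmaleic anhydride is inert to these conditions.

## Compound list

1 | ω-pentadecalactone (oxacyclohexadecan-2-one) | O=C1CCCCCCCCCCCCCCO1 | starting material
2 | methyl 15-hydroxypentadecanoate | COC(=O)CCCCCCCCCCCCCCO | intermediate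
3 | methyl 15-bromopentadecanoate | COC(=O)CCCCCCCCCCCCCCBr | intermediate
4 | (15-methoxy-15-oxopentadecyl)triphenylphosphonium bromide | COC(=O)CCCCCCCCCCCCCC[P+](c1ccccc1)(c1ccccc1)c1ccccc1.[Br-] | intermediate
5 | ethyl (S)-lactate | C[C@H](O)C(=O)OCC | starting material
6 | ethyl (2S)-2-[(tert-butyldimethylsilyl)oxy]propanoate | C[C@H](O[Si](C)(C)C(C)(C)C)C(=O)OCC | intermediate
7 | (2S)-2-[(tert-butyldimethylsilyl)oxy]propanal | C[C@H](O[Si](C)(C)C(C)(C)C)C=O | intermediate
8 | methyl 15-(triphenyl-λ5-phosphanylidene)pentadecanoate (ylide) | COC(=O)CCCCCCCCCCCCCC=P(c1ccccc1)(c1ccccc1)c1ccccc1 | intermediate (not isolated)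
9 | methyl (15Z,17S)-17-[(tert-butyldimethylsilyl)oxy]octadec-15-enoate | COC(=O)CCCCCCCCCCCCC/C=C\[C@H](C)O[Si](C)(C)C(C)(C)C | intermediate
10 | methyl (17S)-17-[(tert-butyldimethylsilyl)oxy]octadecanoate | COC(=O)CCCCCCCCCCCCCCC[C@H](C)O[Si](C)(C)C(C)(C)C | intermediate
11 | methyl pyruvate | CC(=O)C(=O)OC | starting material
12 | lithium enolate of 10 (enolate geometry not specified) | COC(O[Li])=CCCCCCCCCCCCCCC[C@H](C)O[Si](C)(C)C(C)(C)C | intermediate (not isolated)
13 | lithium alkoxide of 14 (C2/C3 diastereomer mixture) | COC(=O)C(CCCCCCCCCCCCCC[C@H](C)O[Si](C)(C)C(C)(C)C)C(C)(O[Li])C(=O)OC | intermediate (not isolated)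
14 | dimethyl 2-[(15S)-15-[(tert-butyldimethylsilyl)oxy]hexadecyl]-3-hydroxy-3-methylbutanedioate (C2/C3 diastereomer mixture) | COC(=O)C(CCCCCCCCCCCCCC[C@H](C)O[Si](C)(C)C(C)(C)C)C(C)(O)C(=O)OC | intermediate
15 | dimethyl 2-[(15S)-15-[(tert-butyldimethylsilyl)oxy]hexadecyl]-3-methyl-3-(tosyloxy)butanedioate (C2/C3 diastereomer mixture) | COC(=O)C(CCCCCCCCCCCCCC[C@H](C)O[Si](C)(C)C(C)(C)C)C(C)(OS(=O)(=O)c1ccc(C)cc1)C(=O)OC | intermediate (not isolated)
16 | dimethyl (2Z)-2-[(15S)-15-[(tert-butyldimethylsilyl)oxy]hexadecyl]-3-methylbut-2-enedioate | COC(=O)/C(C)=C(/CCCCCCCCCCCCCC[C@H](C)O[Si](C)(C)C(C)(C)C)C(=O)OC | intermediate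
17 | dimethyl (2Z)-2-[(15S)-15-hydroxyhexadecyl]-3-methylbut-2-enedioate | COC(=O)/C(C)=C(/CCCCCCCCCCCCCC[C@H](C)O)C(=O)OC | intermediate
18 | disodium (2Z)-2-[(15S)-15-hydroxyhexadecyl]-3-methylbut-2-enedioate | [Na+].[Na+].[O-]C(=O)/C(C)=C(/CCCCCCCCCCCCCC[C@H](C)O)C(=O)[O-] | intermediate (not isolated)
19 | (2Z)-2-[(15S)-15-hydroxyhexadecyl]-3-methylbut-2-enedioic acid | OC(=O)/C(C)=C(/CCCCCCCCCCCCCC[C@H](C)O)C(=O)O | intermediate (not isolated)
20 | 3-[(15S)-15-hydroxyhexadecyl]-4-methylfuran-2,5-dione | C[C@H](O)CCCCCCCCCCCCCCC1=C(C)C(=O)OC1=O | intermediate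
21 | (2S)-16-(4-methyl-2,5-dioxo-2,5-dihydrofuran-3-yl)hexadecan-2-yl acetate | CC(=O)O[C@@H](C)CCCCCCCCCCCCCCC1=C(C)C(=O)OC1=O | target

## Summary

Total step count: 12.
Longest linear sequence: 10 steps (1, 2, 3, 6, 7, 8, 9, 10, 11, 12 from ω-pentadecalactone).

Three steps most likely to fail:

**Step 9 (dehydration: sulfonylation of a hindered tertiary alcohol, E/Z and endo/exo selectivity).** The fallback sets out from 14 and comes back at 21. The double bond is made inside the ring, where it can only be cis. Compound 14 is desilylated (aq. HF, MeCN) to dimethyl 3-hydroxy-2-[(15S)-15-hydroxyhexadecyl]-3-methylbutanedioate F1. This is saponified (LiOH, THF/H2O, rt, then HCl) to 3-hydroxy-2-[(15S)-15-hydroxyhexadecyl]-3-methylbutanedioic acid F2. Excess Ac2O with Et3N and catalytic DMAP (THF, rt → 50 °C) then closes the succinic anhydride and acetylates both hydroxyls, giving (2S)-16-(4-acetoxy-4-methyl-2,5-dioxooxolan-3-yl)hexadecan-2-yl acetate F3 in the flask. F3 loses acetic acid by E1cB elimination of the β-acetoxy group; only the ring C–H next to the carbonyl is acidic, so the alkene can only form endocyclic, and the product is 21 directly.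

**Step 8 (aldol: enolisation or self-condensation of methyl pyruvate, retro-aldol).** The fallback sets out from 10 and comes back at 14. It replaces the strongly basic lithium enolate by a Reformatsky reagent. Compound 10 is α-brominated (LDA, THF, −78 °C; then CBr4) to methyl (17S)-2-bromo-17-[(tert-butyldimethylsilyl)oxy]octadecanoate F4. Zinc insertion (activated Zn dust, TMSCl cat., THF, 50 °C) gives the bromozinc ester enolate of 10 F5. This weakly basic nucleophile adds to the ketone carbonyl of 11 without deprotonating it and gives 14 after aqueous NH4Cl work-up.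

**Step 6 (Wittig: configurational lability of α-silyloxy aldehyde 7, ylide generation beside an ester).** The fallback sets out from 3 and comes back at 10. It avoids aldehyde 7 and sets the stereocentre by asymmetric ketone reduction. Bromide 3 alkylates tert-butyl acetoacetate (K2CO3, NaI cat., DMF, 60 °C) to methyl 16-(tert-butoxycarbonyl)-17-oxooctadecanoate F6. TFA in CH2Cl2 cleaves the tert-butyl ester to 2-acetyl-17-methoxy-17-oxoheptadecanoic acid F7, which decarboxylates in toluene at 90 °C to methyl 17-oxooctadecanoate F8. A Prelog-selective alcohol dehydrogenase (NAD+ cat., i-PrOH/buffer, 30 °C) reduces the methyl ketone to methyl (17S)-17-hydroxyoctadecanoate F9. Silylation (TBSCl, imidazole, DMF) then gives 10.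

## Further compounds

F1 | step 9 | dimethyl 3-hydroxy-2-[(15S)-15-hydroxyhexadecyl]-3-methylbutanedioate | COC(=O)C(CCCCCCCCCCCCCC[C@H](C)O)C(C)(O)C(=O)OC
F2 | step 9 | 3-hydroxy-2-[(15S)-15-hydroxyhexadecyl]-3-methylbutanedioic acid | OC(=O)C(CCCCCCCCCCCCCC[C@H](C)O)C(C)(O)C(=O)O
F3 | step 9 | (2S)-16-(4-acetoxy-4-methyl-2,5-dioxooxolan-3-yl)hexadecan-2-yl acetate | CC(=O)O[C@@H](C)CCCCCCCCCCCCCCC1C(=O)OC(=O)C1(C)OC(C)=O
F4 | step 8 | methyl (17S)-2-bromo-17-[(tert-butyldimethylsilyl)oxy]octadecanoate | COC(=O)C(Br)CCCCCCCCCCCCCC[C@H](C)O[Si](C)(C)C(C)(C)C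
F5 | step 8 | bromozinc ester enolate of 10 (Reformatsky reagent) | COC(O[Zn]Br)=CCCCCCCCCCCCCCC[C@H](C)O[Si](C)(C)C(C)(C)C
F6 | step 6 | methyl 16-(tert-butoxycarbonyl)-17-oxooctadecanoate | CC(=O)C(C(=O)OC(C)(C)C)CCCCCCCCCCCCCCC(=O)OC
F7 | step 6 | 2-acetyl-17-methoxy-17-oxoheptadecanoic acid | CC(=O)C(C(=O)O)CCCCCCCCCCCCCCC(=O)OC
F8 | step 6 | methyl 17-oxooctadecanoate | CC(=O)CCCCCCCCCCCCCCCC(=O)OC
F9 | step 6 | methyl (17S)-17-hydroxyoctadecanoate | C[C@H](O)CCCCCCCCCCCCCCCC(=O)OC
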